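**Retrosynthetic overview**
The strategy rests on the α-methylene-γ-lactone (O–C12(=O)–C11=C13) trans-fused at C7–C8 to the cyclodeca-1(10),4-diene ring, with the free carbinol C6 next to C7: C13–C11–C7 is a 2-carboxyallyl unit, so the C6–C7 bond is cut to a C6 enal and a C13 allylic bromide held in a butenolide on O8.
Ring order: the five-membered lactone ring is closed first (ring-closing metathesis at C7=C11); the ten-membered carbocycle is closed last by intramolecular chromium allylation at C6–C7, which also moves the alkene to C11=C13.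
Chain assembly: C3–C4 Negishi coupling of a homoallylic zinc reagent (C7–C10, C1–C3; C8 from (S)-epichlorohydrin) with a (Z)-iodoalkene (C15, C4–C6 from but-2-yne-1,4-diol); the side-chain acid (from crotonaldehyde) is attached at O15 by Mitsunobu esterification.
Stereochemistry: only C8 is bought; C7 and C6 are set together in the ring closure; the three trisubstituted alkenes come from syn-carboalumination, anti-hydroalumination/iodination and a (Z)-2-iodoenal.

Key step: step 21

Remark: positions are given in germacrane numbering (ring C1–C10; C11, C12, C13 = lactone α-carbon, carbonyl carbon, exocyclic methylene; C14 = methyl on C10; C15 = oxygenated carbon on C4).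

**Route**

Step 1
Reactants: 1 (S)-epichlorohydrin
Product: 2 (S)-1-chloro-5-(trimethylsilyl)pent-4-yn-2-ol
Conditions: trimethylsilylacetylene, n-BuLi, THF, −78 °C; then 1, BF3·OEt2, −78 °C; aq. NH4Cl
Reagents that add atoms: trimethylsilylacetylene, C#C[Si](C)(C)C
Why: BF3-promoted epoxide alkynylation should occur at the unsubstituted epoxide carbon and not at the C–Cl carbon, so the C–O bond of the stereocentre (future C8) is untouched and the alkyne brings C10 and C1.

Step 2
Reactants: 2 (S)-1-chloro-5-(trimethylsilyl)pent-4-yn-2-ol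
Product: 4 (S)-6-(trimethylsilyl)hex-1-en-5-yn-3-ol, via terminal epoxide 3 (not isolated)
Conditions: Me3S+ I− (3.5 equiv), n-BuLi (3.4 equiv), THF, −20 °C to rt
Reagents that add atoms: trimethylsulfonium iodide, C[S+](C)C.[I-]
Why: excess dimethylsulfonium methylide should first close the chlorohydrin to the epoxide (intramolecular Williamson displacement) and then open it at CH2, after which the β-sulfonium alkoxide loses dimethyl sulfide through its ylide to give the vinyl carbinol (one-carbon epoxide-to-allylic-alcohol homologation) without touching the carbinol centre.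

Step 3
Reactants: 4 (S)-6-(trimethylsilyl)hex-1-en-5-yn-3-ol
Product: 5 (S)-tert-butyldimethyl{[6-(trimethylsilyl)hex-1-en-5-yn-3-yl]oxy}silane
Conditions: TBSCl, imidazole, DMF, rt
Reagents that add atoms: tert-butyldimethylsilyl chloride, CC(C)(C)[Si](C)(C)Cl
Why: standard imidazole-mediated O-silylation of a secondary alcohol, done before the alkyne is freed so that no volatile enynol has to be handled.

Step 4
Reactants: 5 (S)-tert-butyldimethyl{[6-(trimethylsilyl)hex-1-en-5-yn-3-yl]oxy}silane
Product: 6 (S)-tert-butyl(hex-1-en-5-yn-3-yloxy)dimethylsilane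
Conditions: K2CO3, MeOH, rt
Reagents that add atoms: none
Why: base-catalysed methanolysis cleaves the C(sp)–Si bond selectively, since the secondary tert-butyldimethylsilyl ether is stable to K2CO3 in methanol.

Step 5
Reactants: 6 (S)-tert-butyl(hex-1-en-5-yn-3-yloxy)dimethylsilane
Product: 9 (S,E)-6-(tert-butyldimethylsilyloxy)-4-methylocta-3,7-dien-1-ol, via alkenyldimethylalane 7 (not isolated), via lithium butylalanate 8 (not isolated)
Conditions: Me3Al (2.5 equiv), Cp2ZrCl2 (0.25 equiv), CH2Cl2, 0 °C to rt; volatiles off, hexane, n-BuLi, 0 °C; ethylene oxide, THF, −30 to 0 °C; aq. NH4Cl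
Reagents that add atoms: trimethylaluminium, C[Al](C)C; ethylene oxide, C1CO1
Why: zirconium-catalysed syn-methylalumination (Negishi carboalumination) should place the C14 methyl on the internal alkyne carbon far faster than it touches the vinyl group, and the derived alanate opens ethylene oxide with retention, so C2 and C3 are added and the C1=C10 alkene is E.

Step 6
Reactants: 9 (S,E)-6-(tert-butyldimethylsilyloxy)-4-methylocta-3,7-dien-1-ol
Product: 10 (S,E)-tert-butyl[(8-iodo-6-methylocta-1,5-dien-3-yl)oxy]dimethylsilane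
Conditions: I2, PPh3, imidazole, CH2Cl2, 0 °C
Reagents that add atoms: iodine, [I][I]
Why: Appel-type iodination converts the primary alcohol into the iodide by SN2 displacement of the alkoxyphosphonium ion and leaves the silyl ether and both alkenes alone.

Step 7
Reactants: 11 but-2-yne-1,4-diol
Product: 12 4-[(4-methoxybenzyl)oxy]but-2-yn-1-ol
Conditions: NaH (1 equiv), 4-methoxybenzyl chloride (1 equiv), 11 (3 equiv), DMF, 0 °C to rt
Reagents that add atoms: 4-methoxybenzyl chloride, COc1ccc(CCl)cc1
Why: Williamson etherification with the diol in excess should give mainly the mono-ether, which differentiates the future C15 and C6 oxygens.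

Step 8
Reactants: 12 4-[(4-methoxybenzyl)oxy]but-2-yn-1-ol
Product: 14 (Z)-3-iodo-4-[(4-methoxybenzyl)oxy]but-2-en-1-ol, via cyclic alkenylalanate 13 (not isolated)
Conditions: NaAlH2(OCH2CH2OCH3)2, THF, 0 °C to rt; EtOAc; I2, THF, −78 to 0 °C
Reagents that add atoms: iodine, [I][I]
Why: hydroxyl-directed anti-hydroalumination delivers hydride to C5 and aluminium to C4 within a five-membered oxa-aluminacycle, and iodinolysis with retention places iodine on C4 cis to the C6 carbinol carbon.

Step 9
Reactants: 14 (Z)-3-iodo-4-[(4-methoxybenzyl)oxy]but-2-en-1-ol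
Product: 15 (Z)-tert-butyl({3-iodo-4-[(4-methoxybenzyl)oxy]but-2-en-1-yl}oxy)dimethylsilane
Conditions: TBSCl, imidazole, CH2Cl2, rt
Reagents that add atoms: tert-butyldimethylsilyl chloride, CC(C)(C)[Si](C)(C)Cl
Why: routine silylation of the primary allylic (C6) alcohol so that no free hydroxyl quenches the organozinc partner.

Step 10
Reactants: 10 (S,E)-tert-butyl[(8-iodo-6-methylocta-1,5-dien-3-yl)oxy]dimethylsilane; 15 (Z)-tert-butyl({3-iodo-4-[(4-methoxybenzyl)oxy]but-2-en-1-yl}oxy)dimethylsilane
Product: 17 (3S,5E,9E)-3,11-bis(tert-butyldimethylsilyloxy)-9-{[(4-methoxybenzyl)oxy]methyl}-5-methylundeca-1,5,9-triene, via alkylzinc iodide 16 (not isolated)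
Conditions: 10, Zn dust (activated with 1,2-dibromoethane and TMSCl), LiCl, THF, 40 °C; then 15, Pd(PPh3)4 (zerovalent palladium, 5 mol %), THF, rt
Reagents that add atoms: none
Why: zinc inserts into the primary C–I bond only, and the Negishi sp3–sp2 coupling forms C3–C4 with retention of the iodoalkene geometry, so C3 ends cis to C6 (ring-cis C4=C5).

Step 11
Reactants: 18 (E)-crotonaldehyde
Product: 19 (Z)-2-iodobut-2-enal
Conditions: I2, K2CO3, DMAP (0.2 equiv), THF/H2O (1:1), rt
Reagents that add atoms: iodine, [I][I]
Why: amine-catalysed α-iodination (conjugate addition of DMAP, iodination of the enolate, elimination) should give the 2-iodoenal with methyl cis to iodine and trans to the formyl group.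

Step 12
Reactants: 19 (Z)-2-iodobut-2-enal
Product: 20 (Z)-2-iodobut-2-en-1-ol
Conditions: NaBH4, MeOH, 0 °C
Reagents that add atoms: none
Why: borohydride 1,2-reduction of the aldehyde leaves the iodoalkene and its geometry untouched.

Step 13
Reactants: 20 (Z)-2-iodobut-2-en-1-ol
Product: 21 (Z)-tert-butyl[(2-iodobut-2-en-1-yl)oxy]diphenylsilane
Conditions: TBDPSCl, imidazole, CH2Cl2, rt
Reagents that add atoms: tert-butyldiphenylsilyl chloride, CC(C)(C)[Si](Cl)(c1ccccc1)c1ccccc1
Why: silylation with the acid-resistant tert-butyldiphenylsilyl group, chosen so that it survives the later removal of the two tert-butyldimethylsilyl ethers.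

Step 14
Reactants: 21 (Z)-tert-butyl[(2-iodobut-2-en-1-yl)oxy]diphenylsilane
Product: 22 (Z)-2-{[(tert-butyldiphenylsilyl)oxy]methyl}but-2-enoic acid
Conditions: CO (3 bar), PdCl2(PPh3)2 (divalent palladium precatalyst, 5 mol %), Et3N, H2O, DMF, 60 °C; aq. citric acid
Reagents that add atoms: carbon monoxide, [C-]#[O+]; water, O
Why: palladium-catalysed hydroxycarbonylation (oxidative addition with retention, CO insertion, hydrolysis of the acylpalladium) puts the carboxyl group where iodine was, so the methyl ends cis to the carboxyl (Z acid).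

Step 15
Reactants: 17 (3S,5E,9E)-3,11-bis(tert-butyldimethylsilyloxy)-9-{[(4-methoxybenzyl)oxy]methyl}-5-methylundeca-1,5,9-triene
Product: 23 (3S,5E,9E)-3,11-bis(tert-butyldimethylsilyloxy)-9-(hydroxymethyl)-5-methylundeca-1,5,9-triene
Conditions: DDQ, CH2Cl2/pH 7 phosphate buffer, 0 °C
Reagents that add atoms: none
Why: oxidative cleavage of the electron-rich 4-methoxybenzyl ether (benzylic hydride abstraction, hydrolysis of the oxocarbenium ion) frees the C15 alcohol while the silyl ethers and isolated alkenes are inert.

Step 16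
Reactants: 23 (3S,5E,9E)-3,11-bis(tert-butyldimethylsilyloxy)-9-(hydroxymethyl)-5-methylundeca-1,5,9-triene; 22 (Z)-2-{[(tert-butyldiphenylsilyl)oxy]methyl}but-2-enoic acid
Product: 24 C15 ester: the 9-CH2–O–C(=O)– ester of 23 with acid 22 (both tert-butyldimethylsilyl ethers and the tert-butyldiphenylsilyl ether in place)
Conditions: PPh3, DIAD, THF, 0 °C to rt
Reagents that add atoms: none
Why: in the Mitsunobu esterification the primary allylic alcohol is activated and the carboxylate acts as nucleophile (SN2), so the acid is never turned into an acylating agent and its Z-enoate cannot isomerise.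

Step 17
Reactants: 24 C15 ester with two tert-butyldimethylsilyl ethers
Product: 25 (3S,5E,9E)-9-(acyloxymethyl)-5-methylundeca-1,5,9-triene-3,11-diol (acyl = (Z)-2-{[(tert-butyldiphenylsilyl)oxy]methyl}but-2-enoyl), the C8/C6 diol
Conditions: CSA (0.2 equiv), MeOH/CH2Cl2 (1:1), 0 °C to rt
Reagents that add atoms: none
Why: acid-catalysed methanolysis removes both tert-butyldimethylsilyl ethers, whereas the bulkier tert-butyldiphenylsilyl ether is cleaved far more slowly under acid and should survive.

Step 18
Reactants: 25 C8/C6 diol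
Product: 26 (2E,6E,9S)-3-(acyloxymethyl)-9-hydroxy-7-methylundeca-2,6,10-trienal (acyl as in 25), the C8-hydroxy C6 enal
Conditions: TEMPO (10 mol %), PhI(OAc)2 (1.1 equiv), CH2Cl2, rt
Reagents that add atoms: none
Why: oxoammonium-mediated oxidation distinguishes the primary allylic C6 alcohol from the secondary C8 alcohol, and its non-basic conditions should keep the ring-cis enal geometry.

Step 19
Reactants: 26 C8-hydroxy C6 enal; 27 2-(bromomethyl)acrylic acid
Product: 28 C8 2-(bromomethyl)acrylate of 26
Conditions: DCC, DMAP (5 mol %), CH2Cl2, −10 to 0 °C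
Reagents that add atoms: none
Why: Steglich esterification acylates the only free hydroxyl without touching the C8 configuration, and low temperature with little DMAP limits quaternisation of the catalyst by the allylic bromide.

Step 20
Reactants: 28 C8 2-(bromomethyl)acrylate of 26
Product: 29 (S)-3-(bromomethyl)-5-substituted furan-2(5H)-one carrying the C9–C10=C1–C2–C3–C4(C15 ester)=C5–C6 enal chain on C8
Conditions: second-generation Hoveyda–Grubbs catalyst, RuCl2(SIMes)(=CH–C6H4-2-OiPr) (10 mol %), toluene (5 mM), 70 °C
Reagents that add atoms: none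
Why: ring-closing metathesis should start at the monosubstituted vinyl group and close onto the 1,1-disubstituted acrylate to form the five-membered butenolide (C7=C11) with loss of ethylene, while the trisubstituted alkenes and the enal are too hindered to take part.

Step 21
Reactants: 29 3-(bromomethyl)butenolide enal
Product: 31 (6R,7S,8S)-6-hydroxy-15-[(Z)-2-{[(tert-butyldiphenylsilyl)oxy]methyl}but-2-enoyloxy]germacra-1(10),4,11(13)-trien-12,8-olide (E at C1=C10, ring-cis at C4=C5), via allylchromium dichloride 30 (not isolated)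
Conditions: CrCl2 (divalent chromium, 12 equiv), THF, rt, syringe-pump addition of 29 (final about 1 mM); aq. NH4Cl
Reagents that add atoms: none
Why: CrCl2 (two equivalents per C–Br bond) reduces the allylic bromide to the allylchromium species 30 (trivalent chromium on C13), which adds to the C6 aldehyde through its γ-carbon C7 in a six-membered cyclic chair array, a Nozaki–Hiyama–Kishi allylation (the chromium form of the Barbier reaction); the closest known reactions are ten-membered germacranolide closures by intramolecular chromium allylation with 2-(alkoxycarbonyl)allyl bromides and intermolecular Barbier allylations of aldehydes with 3-(bromomethyl)furan-2(5H)-ones. The ten-membered carbocycle closes in this one event by exo attack on the aldehyde carbonyl (10-exo-trig), and the allylic transposition shifts the butenolide alkene to C11=C13, so the α-methylene lactone appears without a later methylenation or lactonisation. C7 is controlled by the C8 stereocentre: the aldehyde hangs from C9 and must reach C7 across the flat butenolide, and the chain containing the E C1=C10 alkene is expected to bridge from one face to the other (new bond anti to C9, trans-fused lactone) with less strain than folding back over the face it starts from. C6 is controlled by the chair: the lactone ring holds C8 trans to C13, so the donor is an E-type γ-substituted allylmetal, C5 and C8 both sit equatorial, and the anti C6/C7 pair (6R,7S) should result. The step needs γ- over α-attack and carbonyl over conjugate addition (both normal for allylchromium reagents, which also leave the three ester groups alone at room temperature) and ring closure over oligomerisation (secured by slow addition at high dilution); the facial choice at C7 is the least certain of these.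

Step 22
Reactants: 31 silyl-protected germacranolide
Product: 32 CNP0234544.2, (6R,7S,8S)-6-hydroxy-15-[(Z)-2-(hydroxymethyl)but-2-enoyloxy]germacra-1(10),4,11(13)-trien-12,8-olide
Conditions: HF·pyridine, pyridine, THF, 0 °C to rt
Reagents that add atoms: none
Why: buffered fluoride cleavage of the primary silyl ether avoids basic conditions, which could cause translactonisation to O6 or conjugate addition to the α-methylene lactone.

**Compound list**
1 | (S)-epichlorohydrin | ClC[C@@H]1CO1 | starting material
2 | (S)-1-chloro-5-(trimethylsilyl)pent-4-yn-2-ol | ClC[C@@H](O)CC#C[Si](C)(C)C | intermediate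
3 | (S)-trimethyl[3-(oxiran-2-yl)prop-1-yn-1-yl]silane (terminal epoxide) | C[Si](C)(C)C#CC[C@H]1CO1 | intermediate
4 | (S)-6-(trimethylsilyl)hex-1-en-5-yn-3-ol | C=C[C@@H](O)CC#C[Si](C)(C)C | intermediate
5 | (S)-tert-butyldimethyl{[6-(trimethylsilyl)hex-1-en-5-yn-3-yl]oxy}silane | C=C[C@@H](O[Si](C)(C)C(C)(C)C)CC#C[Si](C)(C)C | intermediate
6 | (S)-tert-butyl(hex-1-en-5-yn-3-yloxy)dimethylsilane | C=C[C@@H](O[Si](C)(C)C(C)(C)C)CC#C | intermediate
7 | (S,E)-[4-(tert-butyldimethylsilyloxy)-2-methylhexa-1,5-dien-1-yl]dimethylalane | C=C[C@@H](O[Si](C)(C)C(C)(C)C)C/C(C)=C/[Al](C)C | intermediate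
8 | lithium butyl[(S,E)-4-(tert-butyldimethylsilyloxy)-2-methylhexa-1,5-dien-1-yl]dimethylalanate | [Li+].CCCC[Al-](C)(C)/C=C(\C)C[C@H](O[Si](C)(C)C(C)(C)C)C=C | intermediate
9 | (S,E)-6-(tert-butyldimethylsilyloxy)-4-methylocta-3,7-dien-1-ol | C=C[C@@H](O[Si](C)(C)C(C)(C)C)C/C(C)=C/CCO | intermediate
10 | (S,E)-tert-butyl[(8-iodo-6-methylocta-1,5-dien-3-yl)oxy]dimethylsilane | C=C[C@@H](O[Si](C)(C)C(C)(C)C)C/C(C)=C/CCI | intermediate
11 | but-2-yne-1,4-diol | OCC#CCO | starting material
12 | 4-[(4-methoxybenzyl)oxy]but-2-yn-1-ol | COc1ccc(COCC#CCO)cc1 | intermediate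
13 | sodium cyclic alkenylalanate (2,2-bis(2-methoxyethoxy)-1,2-oxaaluminol-3-ene carrying CH2O-(4-methoxybenzyl) on C3) | [Na+].COCCO[Al-]1(OCCOC)OCC=C1COCc1ccc(OC)cc1 | intermediate
14 | (Z)-3-iodo-4-[(4-methoxybenzyl)oxy]but-2-en-1-ol | COc1ccc(COC/C(I)=C/CO)cc1 | intermediate
15 | (Z)-tert-butyl({3-iodo-4-[(4-methoxybenzyl)oxy]but-2-en-1-yl}oxy)dimethylsilane | COc1ccc(COC/C(I)=C/CO[Si](C)(C)C(C)(C)C)cc1 | intermediate
16 | [(S,E)-6-(tert-butyldimethylsilyloxy)-4-methylocta-3,7-dien-1-yl]zinc iodide | C=C[C@@H](O[Si](C)(C)C(C)(C)C)C/C(C)=C/CC[Zn]I | intermediate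
17 | (3S,5E,9E)-3,11-bis(tert-butyldimethylsilyloxy)-9-{[(4-methoxybenzyl)oxy]methyl}-5-methylundeca-1,5,9-triene | C=C[C@@H](O[Si](C)(C)C(C)(C)C)C/C(C)=C/CC/C(COCc1ccc(OC)cc1)=C\CO[Si](C)(C)C(C)(C)C | intermediate
18 | (E)-crotonaldehyde | C/C=C/C=O | starting material
19 | (Z)-2-iodobut-2-enal | C/C=C(\I)C=O | intermediate
20 | (Z)-2-iodobut-2-en-1-ol | C/C=C(\I)CO | intermediate
21 | (Z)-tert-butyl[(2-iodobut-2-en-1-yl)oxy]diphenylsilane | C/C=C(\I)CO[Si](c1ccccc1)(c1ccccc1)C(C)(C)C | intermediate
22 | (Z)-2-{[(tert-butyldiphenylsilyl)oxy]methyl}but-2-enoic acid | C/C=C(\C(=O)O)CO[Si](c1ccccc1)(c1ccccc1)C(C)(C)C | intermediate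
23 | (3S,5E,9E)-3,11-bis(tert-butyldimethylsilyloxy)-9-(hydroxymethyl)-5-methylundeca-1,5,9-triene | C=C[C@@H](O[Si](C)(C)C(C)(C)C)C/C(C)=C/CC/C(CO)=C\CO[Si](C)(C)C(C)(C)C | intermediate
24 | C15 ester of 23 with acid 22 | C=C[C@@H](O[Si](C)(C)C(C)(C)C)C/C(C)=C/CC/C(COC(=O)/C(=C\C)CO[Si](c1ccccc1)(c1ccccc1)C(C)(C)C)=C\CO[Si](C)(C)C(C)(C)C | intermediate
25 | C8/C6 diol carrying the C15 ester | C=C[C@@H](O)C/C(C)=C/CC/C(COC(=O)/C(=C\C)CO[Si](c1ccccc1)(c1ccccc1)C(C)(C)C)=C\CO | intermediate
26 | C8-hydroxy C6 enal, (2E,6E,9S)-3-(acyloxymethyl)-9-hydroxy-7-methylundeca-2,6,10-trienal | C=C[C@@H](O)C/C(C)=C/CC/C(COC(=O)/C(=C\C)CO[Si](c1ccccc1)(c1ccccc1)C(C)(C)C)=C\C=O | intermediate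
27 | 2-(bromomethyl)acrylic acid | C=C(CBr)C(=O)O | starting material
28 | C8 2-(bromomethyl)acrylate of 26 | C=C[C@@H](OC(=O)C(=C)CBr)C/C(C)=C/CC/C(COC(=O)/C(=C\C)CO[Si](c1ccccc1)(c1ccccc1)C(C)(C)C)=C\C=O | intermediate
29 | (S)-3-(bromomethyl)butenolide enal | BrCC1=C[C@H](C/C(C)=C/CC/C(COC(=O)/C(=C\C)CO[Si](c2ccccc2)(c2ccccc2)C(C)(C)C)=C\C=O)OC1=O | intermediate
30 | allylchromium dichloride derived from 29 (trivalent chromium on C13) | Cl[Cr](Cl)CC1=C[C@H](C/C(C)=C/CC/C(COC(=O)/C(=C\C)CO[Si](c2ccccc2)(c2ccccc2)C(C)(C)C)=C\C=O)OC1=O | intermediate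
31 | silyl-protected target, (6R,7S,8S)-germacranolide | C=C1C(=O)O[C@H]2C/C(C)=C/CC/C(COC(=O)/C(=C\C)CO[Si](c3ccccc3)(c3ccccc3)C(C)(C)C)=C\[C@@H](O)[C@H]12 | intermediate
32 | CNP0234544.2 | C=C1C(=O)O[C@H]2C/C(C)=C/CC/C(COC(=O)/C(=C\C)CO)=C\[C@@H](O)[C@H]12 | target

**Step count**
Total: 22 steps. Longest linear sequence: 15 steps (steps 1–6, 10, 15–22).

**Steps most likely to fail**

1. Step 21 (ring closure). What may go wrong: intermolecular addition or protonation of the allylchromium may outrun closure of the ten-membered ring, and a loose, non-chair addition may erode the facial preference at C7 or the anti C6/C7 relationship. Fallback, setting out from 29 and coming back at 31: the reductive metalation in the flask is replaced by a pre-formed main-group allyl donor. Borylation of the allylic bromide with bis(pinacolato)diboron and Pd2(dba)3 (zerovalent palladium, ligand-free so that the C15 allylic ester is not ionised) in THF at 40 °C should give the pinacol allylboronate F1. As a 2-carbonyl-substituted allylboronate it should not add to the aldehyde at room temperature and can be purified. It is then cyclised at high dilution with catalytic Sc(OTf)3 in CH2Cl2 (−40 °C to rt) through a compact boron-centred chair, and aqueous work-up gives 31.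

2. Step 20 (ring-closing metathesis). What may go wrong: the allylic bromide may decompose the ruthenium carbene or be lost from the product during prolonged heating, so that the vinyl group dimerises instead of closing the lactone ring. Fallback, setting out from 26 and coming back at 29: the halide is introduced only after the ring exists. Esterification of 26 with 2-{[(triethylsilyl)oxy]methyl}acrylic acid (a known reagent, C=C(CO[Si](CC)(CC)CC)C(=O)O; DCC, DMAP cat., CH2Cl2, 0 °C) gives the halide-free C8 2-{[(triethylsilyl)oxy]methyl}acrylate F2; with no allylic bromide present, quaternisation of DMAP is also avoided. Ring-closing metathesis with the same catalyst gives the 3-{[(triethylsilyl)oxy]methyl}butenolide enal F3. AcOH/THF/H2O at rt removes the triethylsilyl group while the tert-butyldiphenylsilyl ether stays, giving the 3-(hydroxymethyl)butenolide enal F4. PBr3 in Et2O at −10 °C then converts the allylic alcohol into bromide 29.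

3. Step 5 (methylalumination and epoxide opening in one flask). What may go wrong: the hindered alanate may open ethylene oxide slowly, so that protonolysis on work-up gives the 2-methylalkene instead of the chain-extended alcohol. Fallback, setting out from 6 (methylalumination to 7 as before) and, with 15, coming back at 17, so that 9, 10 and 16 are bypassed: the union is moved from C3–C4 to C1–C2. Iodinolysis of 7 (I2, THF, −30 °C) gives (S,E)-tert-butyl[(6-iodo-5-methylhexa-1,5-dien-3-yl)oxy]dimethylsilane F5. Separately, Stille coupling of 15 with tributyl(vinyl)stannane (Pd(PPh3)4, zerovalent palladium, LiCl, DMF, 60 °C) gives the diene (E)-tert-butyl({3-[(4-methoxybenzyloxy)methyl]penta-2,4-dien-1-yl}oxy)dimethylsilane F6. 9-BBN in THF hydroborates its terminal vinyl group at C2 to give the B-alkyl-9-borabicyclo[3.3.1]nonane F7, which is used directly. B-alkyl Suzuki–Miyaura coupling with F5 (PdCl2(dppf), divalent palladium precatalyst, AsPh3, Cs2CO3, DMF/H2O, rt) forms C1–C2 with retention and gives 17.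

Further compounds
F1 | step 21 | pinacol allylboronate, (S)-3-[(4,4,5,5-tetramethyl-1,3,2-dioxaborolan-2-yl)methyl]butenolide enal | CC1(C)OB(CC2=C[C@H](C/C(C)=C/CC/C(COC(=O)/C(=C\C)CO[Si](c3ccccc3)(c3ccccc3)C(C)(C)C)=C\C=O)OC2=O)OC1(C)C
F2 | step 20 | C8 2-{[(triethylsilyl)oxy]methyl}acrylate of 26 | C=C[C@@H](OC(=O)C(=C)CO[Si](CC)(CC)CC)C/C(C)=C/CC/C(COC(=O)/C(=C\C)CO[Si](c1ccccc1)(c1ccccc1)C(C)(C)C)=C\C=O
F3 | step 20 | (S)-3-{[(triethylsilyl)oxy]methyl}butenolide enal | CC[Si](CC)(CC)OCC1=C[C@H](C/C(C)=C/CC/C(COC(=O)/C(=C\C)CO[Si](c2ccccc2)(c2ccccc2)C(C)(C)C)=C\C=O)OC1=O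
F4 | step 20 | (S)-3-(hydroxymethyl)butenolide enal | OCC1=C[C@H](C/C(C)=C/CC/C(COC(=O)/C(=C\C)CO[Si](c2ccccc2)(c2ccccc2)C(C)(C)C)=C\C=O)OC1=O
F5 | step 5 | (S,E)-tert-butyl[(6-iodo-5-methylhexa-1,5-dien-3-yl)oxy]dimethylsilane | C=C[C@@H](O[Si](C)(C)C(C)(C)C)C/C(C)=C/I
F6 | step 5 | (E)-tert-butyl({3-[(4-methoxybenzyloxy)methyl]penta-2,4-dien-1-yl}oxy)dimethylsilane | C=C/C(COCc1ccc(OC)cc1)=C\CO[Si](C)(C)C(C)(C)C
F7 | step 5 | B-alkyl-9-borabicyclo[3.3.1]nonane from F6 (boron on C2) | COc1ccc(COC/C(CCB2C3CCCC2CCC3)=C/CO[Si](C)(C)C(C)(C)C)cc1
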